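**Numbering of the compounds:** 1 2-ethylresorcinol; 2 4-bromo-2-ethylresorcinol; 3 bromo hydroxyquinone; 4 racemic trione ether; 5 (R)-trione ether; 6 methyl 4-methoxy-3-oxobutanoate; 7 silyl enol ether; 8 lithium dienolate; 9 bis(silyloxy)diene; 10 twofold cycloadduct; 11 tetrakis(trimethylsilyl) ether; 12 dimethyl ether of the target; 13 target.

## Analysis of the target

Compound 13 (C24H18O12) consists of two C12 bicycles joined through one ether oxygen. Unit A is a 3-ethyl-5,7,8-trihydroxy-1,4-naphthoquinone carrying that oxygen at C2. Unit B is a 2-ethyl-5,6,8-trihydroxynaphthalene-1,3,4(2H)-trione carrying it at C2. C2 of unit B is the only stereocentre: a fully substituted, S-configured carbon holding ethyl and the quinonyloxy group between the C1 and C3 carbonyls. It has no α-hydrogen, so it can only be lost by breaking the O–C2 bond. The sensitive groups are the vicinal C3/C4 dione next to a third carbonyl (hydration, benzilic-acid-type ring contraction, retro-Claisen cleavage with base), the quinonyl ether (a vinylogous ester open to addition–elimination at C2 of unit A), and six phenolic hydroxyls on redox-active rings. The difficulty is to make a tetrasubstituted C–O centre between two ketones with an electron-poor oxygen partner, and to write two dense, nearly identical oxygen patterns without a long protecting-group sequence. Formally 13 is the dehydro dimer of one hydroxyquinone, C3 of one molecule bonded to O2 of the other. The strategy rests on the common trihydroxybenzo ring: hydroxyls at C5, C6, C8 of unit B and at C8, C7, C5 of unit A. In each half the isolated hydroxyl (C8 of B, C5 of A) is peri to the carbonyl that adjoins the ethyl-bearing carbon, so one oxygenated diene can lay down both rings on a monocyclic bis-enedione.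

## Retrosynthetic reasoning

**13 from 12.** The last operation removes two methyl groups, from O8 of unit A and O5 of unit B. These are the oxygens the diene brings in as enol-ether methoxy groups. Each lies peri to a carbonyl (C1=O of A, C4=O of B) and ortho to a free hydroxyl, so a chelating boron halide should remove them at low temperature. No other protecting group is carried, and 12 differs from 13 by two carbons only.

**12 from 5 and two molecules of 9.** In each half of 12 the bonds C4a–C5 and C8a–C8 are cut, four bonds in all, which opens both benzenoid rings. This is the place to cut because the two rings are identical in substitution and can be supplied by one reagent. It reduces a C26 compound to the C16 ether 5, which already holds the stereocentre, the ether and every carbonyl at the final oxidation level. The forward reaction has to add 9 twice, to the C5=C6 bond of the quinone ring and the C5=C6 bond of the trione ring, then lose HBr and methanol from each adduct (via 10 and 11). Orientation is assigned by bromine, which in 5 sits on C5 of the quinone ring and on C6 of the trione ring, in both cases beside the carbonyl that flanks the ethyl-bearing carbon.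

**5 from 4, and 4 from two molecules of 3.** The O–C2 bond of the trione ring is cut. Both halves of 4 are the same C8 hydroxyquinone 3 in two oxidation states, so 4 equals two molecules of 3 less two hydrogens. Cutting the other C–O bond would need a base-labile tertiary α-hydroxy trione as nucleophile and a quinone electrophile with two competing leaving groups. The forward reaction is a one-electron oxidation of 3 to a radical delocalised over O2, C3 and O4, followed by C3–O2 coupling. The radical is planar, so 4 forms as a racemate, and the R antipode 5 is separated directly afterwards on a chiral phase. An enantioselective oxidative coupling of this kind cannot be defended, so a resolution placed at the earliest and cheapest point is preferred.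

**3 from 2, and 2 from 1.** The quinone carbonyl at the former C6 of the resorcinol is introduced by oxidation para to a hydroxyl, and the bromine by electrophilic substitution. Bromine goes in first: on the aromatic ring the two hydroxyls of 1 direct it to C4, whereas bromination of the quinone would not distinguish C5 from C6.

**9 from 7 via 8, and 7 from 6.** The two O–Si bonds are cut. Enol silylation of keto ester 6 gives 7, γ-deprotonation gives dienolate 8, and O-silylation gives 9. The 4-methoxy group of 6 becomes the peri methoxy groups of 12.

## Alternatives that were turned down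

**Alternative 1:** ketene–ynol ether benzannulation of the quinone half.
- Disconnection: the quinonoid ring of unit A is opened at C1–C2, C3–C4 and C4–C4a (numbering of 13). C2 and C3, with the ether oxygen and the ethyl group, come from the chiral ynol ether (1R,2R)-2-(but-1-yn-1-yloxy)-2-ethyl-5,6,8-trimethoxy-1-(methoxymethoxy)-1,2,3,4-tetrahydronaphthalene (A2); the rest comes from an arylketene.
- Forward key step: Wolff rearrangement of an aryl diazomethyl ketone gives the arylketene, which adds [2+2] to A2. The 4-arylcyclobutenone opens (4π) to a dienylketene, and 6π closure onto the arene with tautomerisation gives the naphthol 2-ethyl-3-{[(1R,2R)-2-ethyl-5,6,8-trimethoxy-1-(methoxymethoxy)-1,2,3,4-tetrahydronaphthalen-2-yl]oxy}-5,6,8-trimethoxynaphthalen-1-ol (A1).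
- For: the polarity of the ynol ether fixes the regiochemistry, and benzannulation of ketenes with heteroatom-substituted alkynes is established in kind. The stereocentre is set on a robust tetralin by conventional asymmetric chemistry and carried as an inert alkyl ether. On absolute stereocontrol and on precedent for the key step this alternative is stronger than the chosen route.
- Against: A2 is an alkynyl ether of a hindered tertiary alcohol, which is hard to make. A1 is also far from 13. In unit B, C1 is a protected carbinol and C3 and C4 are methylenes, so three ring carbons must be raised to ketones next to the tertiary ether. Unit A still needs oxidation to the quinone. Six aryl methyl ethers must be cleaved, two of them (O7 of unit A, O6 of unit B) not peri to a carbonyl and so outside mild chelation-controlled cleavage.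
- Comparison: the chosen route gives up catalytic stereocontrol. In return both benzenoid rings arrive at the final oxidation level in one step from 5, no oxidation follows formation of the ether, and only two peri methyl ethers remain. The whole route is eight steps against a sequence several times longer.

**Alternative 2:** biomimetic folding of a masked polyketide.
- Disconnection: both rings of unit B are opened at C4a–C8a (aldol) and C2–C3 (Claisen). A linear tetraoxo ester, masked as a pyrone, carries the aryloxy group of a fully methylated unit A.
- Forward key step: methoxide opens the pyrone; the polyketo ester cyclises by aldol condensation and then Claisen condensation to 2-[(3-ethyl-1,4,5,7,8-pentamethoxynaphthalen-2-yl)oxy]naphthalene-1,3,6,8-tetrol (A3).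
- For: cheap reagents, one flask for two rings, cyclisations of a well-known kind, and a robust diaryl ether as the linkage. On the reliability of the ring-forming event it is stronger than the chosen route.
- Against: A3 lacks the ethyl group and the stereocentre at C2 of unit B, and lacks the oxygens at C4 and C5. What remains is an enantioselective dearomatising C-ethylation of a carbon that already bears aryloxy (O-alkylation competes), two further ring oxygenations, oxidation of unit A to the quinone (where the 1,4- and 5,8-dimethoxy pairs compete), and three more demethylations.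
- Comparison: the hardest problems are postponed to the most valuable intermediate. The chosen route settles oxygenation and stereocentre before its key step and finishes in one step after it.

**Alternative 3:** chromium carbene benzannulation of the quinone half.
- Disconnection: the quinonoid ring of unit A is opened at C3–C4, C1–C2 and C1–C8a, giving an aryl(methoxy)carbene complex (CO)5Cr=C(OMe)Ar, the same ynol ether A2, and carbon monoxide.
- Forward key step: alkyne insertion, CO insertion to a vinylketene complex and electrocyclisation give 3-ethyl-2-{[(1R,2R)-2-ethyl-5,6,8-trimethoxy-1-(methoxymethoxy)-1,2,3,4-tetrahydronaphthalen-2-yl]oxy}-4,5,7,8-tetramethoxynaphthalen-1-ol (A4).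
- For: A4 carries both quinone oxygens of unit A as a 4-methoxy-1-naphthol, one oxidative demethylation from the quinone. On this point it is stronger than alternative 1 and as direct as the chosen route. Stereocontrol is again conventional.
- Against: the metal is stoichiometric. The steric rule should place the bulky alkoxy carbon next to the hydroxyl as required, but donor-substituted alkynes are known to divert such carbenes into insertion products without CO uptake, so the orientation is not assured. The difficult access to A2 and the long oxidation and deprotection sequence on unit B are the same as in alternative 1.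
- Comparison: the chosen route has a less precedented key step and resolves a racemate, but it is metal-free at the key step, convergent on one C8 building block, and much shorter.

Key step: step 7

Remark: the quaternary carbon is formed as a racemate and the required antipode 5 is taken by chromatography on a chiral phase. Which eluted antipode is 5 is assumed to be settled by anomalous-dispersion X-ray analysis (two bromine atoms). The descriptor is R in 5 and 10 and S in 11 to 13 without any change at the centre, because bromine on the neighbouring carbon alters the priorities.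

## Route

Step 1
Reactants: 1 2-ethylbenzene-1,3-diol (2-ethylresorcinol)
Product: 2 4-bromo-2-ethylbenzene-1,3-diol
Conditions: NBS (1.0 equiv), MeCN, −20 → 0 °C
Reagents that add atoms: N-bromosuccinimide, O=C1CCC(=O)N1Br
Why: Electrophilic aromatic bromination; both hydroxyls direct to the equivalent positions C4 and C6 while C2 is blocked by ethyl, and one equivalent at low temperature should stop at the monobromide because the first bromine deactivates the ring.

Step 2
Reactants: 2 4-bromo-2-ethylbenzene-1,3-diol
Product: 3 5-bromo-3-ethyl-2-hydroxycyclohexa-2,5-diene-1,4-dione (5-bromo-3-ethyl-2-hydroxy-1,4-benzoquinone)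
Conditions: ON(SO3K)2 (2.3 equiv), KH2PO4, H2O/acetone, 0 °C → rt; then acidify to pH 2
Reagents that add atoms: potassium nitrosodisulfonate, [K+].[K+].[O-]S(=O)(=O)N([O])S(=O)(=O)[O-]
Why: Teuber oxidation; two nitrosodisulfonate radicals take the phenol through the aryloxyl radical to a para-oxygenated dienone that loses imidodisulfonate. The only unsubstituted position para to a hydroxyl is C6, so the new carbonyl should go there, and the second hydroxyl remains as the acidic enol of the 2-hydroxy-1,4-quinone.

Step 3
Reactants: 3 5-bromo-3-ethyl-2-hydroxy-1,4-benzoquinone (two molecules)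
Product: 4 rac-6-bromo-2-[(5-bromo-3-ethyl-1,4-benzoquinon-2-yl)oxy]-2-ethylcyclohex-5-ene-1,3,4-trione
Conditions: PbO2 (0.6 equiv), AcOH, 15–20 °C
Reagents that add atoms: none
Why: Oxidative dehydrodimerisation of a 2-hydroxy-3-alkylquinone, the coupling by which PbO2 converts 2-hydroxy-3-alkyl-1,4-naphthoquinones into 2-alkyl-2-(quinonyloxy)-1,3,4-triones. The tricarbonyl-stabilised radical has spin at O2 and at the ethyl-bearing C3; C–C coupling would join two fully substituted carbons and O–O coupling is reversible, so C3–O2 coupling should prevail. The planar radical gives the quaternary centre as a racemate.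

Step 4
Reactants: 4 rac-6-bromo-2-[(5-bromo-3-ethyl-1,4-benzoquinon-2-yl)oxy]-2-ethylcyclohex-5-ene-1,3,4-trione
Product: 5 (2R)-6-bromo-2-[(5-bromo-3-ethyl-1,4-benzoquinon-2-yl)oxy]-2-ethylcyclohex-5-ene-1,3,4-trione
Conditions: preparative HPLC, immobilised amylose tris(3,5-dimethylphenylcarbamate) on silica, n-heptane/EtOAc, rt
Reagents that add atoms: none
Why: Resolution of a racemate by preparative chromatography on a chiral stationary phase; the aprotic eluent avoids hemiketals at the vicinal dione, and the centre has no α-hydrogen and should be configurationally stable. The absolute configuration of the collected antipode is to be assigned by X-ray diffraction with anomalous dispersion from the two bromine atoms.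

Step 5
Reactants: 6 methyl 4-methoxy-3-oxobutanoate
Product: 7 methyl (2Z)-4-methoxy-3-(trimethylsilyloxy)but-2-enoate
Conditions: Me3SiCl, NEt3, toluene, rt
Reagents that add atoms: chlorotrimethylsilane, C[Si](C)(C)Cl
Why: Soft enolisation and O-silylation of a β-keto ester gives the conjugated 3-silyloxy enoate. Either double-bond geometry serves, because this bond becomes the central single bond of the diene.

Step 6
Reactants: 7 methyl (2Z)-4-methoxy-3-(trimethylsilyloxy)but-2-enoate
Product: 9 (1Z,3Z)-1,4-dimethoxy-1,3-bis(trimethylsilyloxy)buta-1,3-diene, via lithium dienolate 8 (not isolated)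
Conditions: LiN(i-Pr)2, THF, −78 °C; then Me3SiCl, −78 → 0 °C
Reagents that add atoms: chlorotrimethylsilane, C[Si](C)(C)Cl
Why: γ-Deprotonation of the vinylogous ester to the dienolate and O-silylation at the ester oxygen, the standard preparation of 1,3-bis(silyloxy)buta-1,3-dienes; the 4-methoxy group ends on the nucleophilic terminus of the diene.

Step 7
Reactants: 5 (2R)-6-bromo-2-[(5-bromo-3-ethyl-1,4-benzoquinon-2-yl)oxy]-2-ethylcyclohex-5-ene-1,3,4-trione; 9 (1Z,3Z)-1,4-dimethoxy-1,3-bis(trimethylsilyloxy)buta-1,3-diene (two molecules react)
Product: 12 (2S)-2-ethyl-2-[(3-ethyl-5,7-dihydroxy-8-methoxy-1,4-dioxo-1,4-dihydronaphthalen-2-yl)oxy]-6,8-dihydroxy-5-methoxynaphthalene-1,3,4(2H)-trione, via twofold bromo cycloadduct 10 (not isolated), via tetrakis(trimethylsilyl) ether 11 (not isolated)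
Conditions: 9 (5 equiv), CH2Cl2, −78 → 0 °C; then 1 M aq HCl, THF, 0 °C
Reagents that add atoms: none
Why: Proposed new method: each C(Br)=CH unit between two carbonyls is a strongly electron-poor dienophile and the diene is polarised so that its methoxy-bearing C4 is the nucleophilic end; C4 should bond to the unbrominated carbon (C6 of the quinone ring, C5 of the trione ring) in a Michael-like first event and the ketene-acetal carbon C1 should then close onto the bromine-bearing carbon, an asynchronous [4+2] that in its stepwise limit is a 6-(enolexo)-exo-trig closure, so that each new six-membered ring is formed through C4a–C5 and C8a–C8. Loss of HBr across the ring fusion of 10 restores the enedione, and 1,4-elimination of methanol (methoxide from the mixed silyl acetal carbon, hydrogen from the CH(OMe) carbon) aromatises each ring to 11; aqueous acid then removes the four silyl groups, leaving hydroxyls at the former silyloxy carbons and methoxy groups peri to C1=O of unit A and to C4=O of unit B. The closest known reaction type is the halogen-directed cycloaddition of 2-bromo-1,4-quinones with 1,3-bis(silyloxy)buta-1,3-dienes followed by aromatisation; the quinone half of 5 belongs to that class, whereas a 6-bromocyclohex-5-ene-1,3,4-trione has not served as the dienophile and two such annulations have not been run on one ether-linked bis-enedione. No stereocentre that survives is created: the eight sp3 centres of 10 are erased on aromatisation, and C2 of the trione ring, lacking an α-hydrogen, is untouched. The step needs regioselectivity in both halves and chemoselectivity for C=C over the vicinal C3/C4 dione. The first is secured by bromine, which in each half sits beside the carbonyl adjoining the ethyl-bearing carbon and sends the ketene-acetal carbon to that side; the second by low temperature and the absence of a Lewis acid, under which uncatalysed carbonyl addition of a silyl ketene acetal is slow. The tetrasubstituted, donor-substituted C2=C3 bond of the quinone ring should not compete.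

Step 8
Reactants: 12 (2S)-2-ethyl-2-[(3-ethyl-5,7-dihydroxy-8-methoxy-1,4-dioxo-1,4-dihydronaphthalen-2-yl)oxy]-6,8-dihydroxy-5-methoxynaphthalene-1,3,4(2H)-trione
Product: 13 (2S)-2-ethyl-2-[(3-ethyl-5,7,8-trihydroxy-1,4-dioxo-1,4-dihydronaphthalen-2-yl)oxy]-5,6,8-trihydroxynaphthalene-1,3,4(2H)-trione
Conditions: BCl3 (8 equiv), CH2Cl2, −78 → 0 °C; then H2O/MeOH
Reagents that add atoms: none
Why: Chelation-assisted Lewis-acid demethylation; BCl3 binds between the peri carbonyl and the methoxy oxygen and chloride removes the methyl group by SN2, and both methoxy groups (O8 of unit A, O5 of unit B) are peri to a carbonyl. The linking oxygen is a poorly basic vinylogous ester oxygen on an electron-poor carbon and should survive at low temperature; C2 is not touched.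

## Compound list

1 | 2-ethylbenzene-1,3-diol (2-ethylresorcinol) | CCc1c(O)cccc1O | starting material
2 | 4-bromo-2-ethylbenzene-1,3-diol | CCc1c(O)ccc(Br)c1O | intermediate
3 | 5-bromo-3-ethyl-2-hydroxycyclohexa-2,5-diene-1,4-dione | CCC1=C(O)C(=O)C=C(Br)C1=O | intermediate
4 | rac-6-bromo-2-[(5-bromo-3-ethyl-1,4-benzoquinon-2-yl)oxy]-2-ethylcyclohex-5-ene-1,3,4-trione (racemate) | CCC1=C(OC2(CC)C(=O)C(=O)C=C(Br)C2=O)C(=O)C=C(Br)C1=O | intermediate
5 | (2R)-6-bromo-2-[(5-bromo-3-ethyl-1,4-benzoquinon-2-yl)oxy]-2-ethylcyclohex-5-ene-1,3,4-trione | CCC1=C(O[C@]2(CC)C(=O)C(=O)C=C(Br)C2=O)C(=O)C=C(Br)C1=O | intermediate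
6 | methyl 4-methoxy-3-oxobutanoate | COCC(=O)CC(=O)OC | starting material
7 | methyl (2Z)-4-methoxy-3-(trimethylsilyloxy)but-2-enoate | COC/C(O[Si](C)(C)C)=C/C(=O)OC | intermediate
8 | lithium (1E,3Z)-1,4-dimethoxy-3-(trimethylsilyloxy)buta-1,3-dien-1-olate (not isolated) | CO/C=C(\O[Si](C)(C)C)/C=C(/OC)[O-].[Li+] | intermediate
9 | (1Z,3Z)-1,4-dimethoxy-1,3-bis(trimethylsilyloxy)buta-1,3-diene | CO/C=C(\O[Si](C)(C)C)/C=C(/OC)O[Si](C)(C)C | intermediate
10 | (2R)-8a-bromo-2-{[4a-bromo-3-ethyl-5,8-dimethoxy-1,4-dioxo-5,7-bis(trimethylsilyloxy)-1,4,4a,5,8,8a-hexahydronaphthalen-2-yl]oxy}-2-ethyl-5,8-dimethoxy-6,8-bis(trimethylsilyloxy)-4a,5,8,8a-tetrahydronaphthalene-1,3,4(2H)-trione, mixture of diastereomers at the eight new sp3 centres (not isolated) | CCC1=C(O[C@]2(CC)C(=O)C(=O)C3C(OC)C(O[Si](C)(C)C)=CC(OC)(O[Si](C)(C)C)C3(Br)C2=O)C(=O)C2C(OC)C(O[Si](C)(C)C)=CC(OC)(O[Si](C)(C)C)C2(Br)C1=O | intermediate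
11 | (2S)-2-ethyl-2-{[3-ethyl-8-methoxy-1,4-dioxo-5,7-bis(trimethylsilyloxy)-1,4-dihydronaphthalen-2-yl]oxy}-5-methoxy-6,8-bis(trimethylsilyloxy)naphthalene-1,3,4(2H)-trione (not isolated) | CCC1=C(O[C@]2(CC)C(=O)C(=O)c3c(OC)c(O[Si](C)(C)C)cc(O[Si](C)(C)C)c3C2=O)C(=O)c2c(OC)c(O[Si](C)(C)C)cc(O[Si](C)(C)C)c2C1=O | intermediate
12 | (2S)-2-ethyl-2-[(3-ethyl-5,7-dihydroxy-8-methoxy-1,4-dioxo-1,4-dihydronaphthalen-2-yl)oxy]-6,8-dihydroxy-5-methoxynaphthalene-1,3,4(2H)-trione | CCC1=C(O[C@]2(CC)C(=O)C(=O)c3c(OC)c(O)cc(O)c3C2=O)C(=O)c2c(OC)c(O)cc(O)c2C1=O | intermediate
13 | (2S)-2-ethyl-2-[(3-ethyl-5,7,8-trihydroxy-1,4-dioxo-1,4-dihydronaphthalen-2-yl)oxy]-5,6,8-trihydroxynaphthalene-1,3,4(2H)-trione | CCC1=C(O[C@]2(CC)C(=O)C(=O)c3c(O)c(O)cc(O)c3C2=O)C(=O)c2c(O)c(O)cc(O)c2C1=O | target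

## Step count and least certain steps

Total step count: 8. Longest linear sequence: 6 steps (steps 1, 2, 3, 4, 7, 8); the diene branch (steps 5 and 6) joins at step 7.

**Step 7 (key step, Proposed new method).** Several processes may interfere:
- Reversed orientation in the trione half, because C4=O, activated by the neighbouring C3=O, may outweigh the bromine and draw the nucleophilic diene terminus to C6.
- Carbonyl addition of the silyl ketene acetal to the vicinal dione instead of cycloaddition.
- Cleavage of the quinonyl ether by addition–elimination of liberated methanol or bromide at C2 of the quinone ring.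
- Loss of optical purity through reversible homolysis of the O–C2 bond if the mixture is warmed.

Fallback with known chemistry, setting out from 3 and 9 and returning at 12: the annulation is run on the monomeric bromo hydroxyquinone. Compound 3 is O-silylated in the flask by excess 9 and then behaves as an ordinary 2-bromoquinone toward the diene, giving after acid work-up 3-ethyl-2,5,7-trihydroxy-8-methoxy-1,4-naphthoquinone F1. Dehydrodimerisation of F1 with PbO2 in AcOH, on the naphthoquinone class for which this coupling is established, gives the racemic dimethyl ether F2. Separation on the chiral phase of step 4 gives 12, and the route resumes at step 8. The free 5- and 7-hydroxyls of F1 are the weak point of this variant; the vinylogous-acid 2-hydroxyl should be oxidised first.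

**Step 3.** The coupling may join the wrong atoms (C3–C3, or C3–O4 leading to a 1,2-quinone ether), and acetate may add to the bromo enedione during the oxidation. Fallback, setting out from 3 and returning at 4: a polar coupling on trivalent iodine replaces radical recombination. Iodosylbenzene (PhIO, 0.5 equiv, CH2Cl2, molecular sieves) should convert 3, as it does carboxylic acids, into bis[(5-bromo-3-ethyl-1,4-benzoquinon-2-yl)oxy](phenyl)-λ3-iodane F3. On warming, the oxygen of one ligand attacks C3 of the other with loss of iodobenzene. This is the pathway of α-acyloxylation of 2-substituted 1,3-dicarbonyl compounds by trivalent-iodine carboxylates.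

**Step 4.** Hydration or hemiketal formation at C3 on the column may broaden or split the peaks, and slow homolysis of the O–C2 bond during concentration would erode purity. Fallback, setting out from 4 and returning at 13: the racemate is taken through steps 7 and 8, via the racemic dimethyl ether F2 already described, to the racemic target F4. Its antipodes are separated on the same chiral phase, and the assignment then rests on chiroptical comparison.

**Step 8.** Chloride may cleave the quinonyl ether by addition–elimination at C2 of the quinone ring under boron activation, and boron chelates of the peri-hydroxy carbonyl units may resist hydrolysis. Fallback, setting out from 5 and returning at 13: the methyl ethers are avoided by changing the spectator group on the diene.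
- The known keto ester methyl 4-[(tert-butyldimethylsilyl)oxy]-3-oxobutanoate F5 is silylated as in step 5 to methyl (2Z)-4-[(tert-butyldimethylsilyl)oxy]-3-(trimethylsilyloxy)but-2-enoate F6.
- F6 is converted as in step 6 into (1Z,3Z)-4-[(tert-butyldimethylsilyl)oxy]-1-methoxy-1,3-bis(trimethylsilyloxy)buta-1,3-diene F7.
- Annulation of 5 with F7 under the conditions of step 7 should give (2S)-5-[(tert-butyldimethylsilyl)oxy]-2-{[8-[(tert-butyldimethylsilyl)oxy]-3-ethyl-5,7-dihydroxy-1,4-dioxo-1,4-dihydronaphthalen-2-yl]oxy}-2-ethyl-6,8-dihydroxynaphthalene-1,3,4(2H)-trione F8.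
- The two aryl silyl ethers of F8 are removed with HF·pyridine in MeCN at 0 °C to give 13.

**Step 2.** Oxidation may take place at the brominated C4 with loss of bromide, and the product may be over-oxidised. Fallback, setting out from 1 and returning at 3: exhaustive bromination (NBS, 2.1 equiv) gives 4,6-dibromo-2-ethylbenzene-1,3-diol F9. Oxidation with PhI(OAc)2 in aqueous MeCN then proceeds by ipso attack of water at a brominated position and loss of HBr. By symmetry, attack at either bromine, para or ortho to the oxidised hydroxyl, leads after tautomerisation to 3.

## Further compounds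

F1 | step 7 | 3-ethyl-2,5,7-trihydroxy-8-methoxy-1,4-naphthoquinone | CCC1=C(O)C(=O)c2c(OC)c(O)cc(O)c2C1=O
F2 | step 7 | rac-2-ethyl-2-[(3-ethyl-5,7-dihydroxy-8-methoxy-1,4-dioxo-1,4-dihydronaphthalen-2-yl)oxy]-6,8-dihydroxy-5-methoxynaphthalene-1,3,4(2H)-trione | CCC1=C(OC2(CC)C(=O)C(=O)c3c(OC)c(O)cc(O)c3C2=O)C(=O)c2c(OC)c(O)cc(O)c2C1=O
F3 | step 3 | bis[(5-bromo-3-ethyl-1,4-benzoquinon-2-yl)oxy](phenyl)-λ3-iodane | CCC1=C(OI(c2ccccc2)OC2=C(CC)C(=O)C(Br)=CC2=O)C(=O)C=C(Br)C1=O
F4 | step 4 | rac-2-ethyl-2-[(3-ethyl-5,7,8-trihydroxy-1,4-dioxo-1,4-dihydronaphthalen-2-yl)oxy]-5,6,8-trihydroxynaphthalene-1,3,4(2H)-trione | CCC1=C(OC2(CC)C(=O)C(=O)c3c(O)c(O)cc(O)c3C2=O)C(=O)c2c(O)c(O)cc(O)c2C1=O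
F5 | step 8 | methyl 4-[(tert-butyldimethylsilyl)oxy]-3-oxobutanoate | COC(=O)CC(=O)CO[Si](C)(C)C(C)(C)C
F6 | step 8 | methyl (2Z)-4-[(tert-butyldimethylsilyl)oxy]-3-(trimethylsilyloxy)but-2-enoate | COC(=O)/C=C(/CO[Si](C)(C)C(C)(C)C)O[Si](C)(C)C
F7 | step 8 | (1Z,3Z)-4-[(tert-butyldimethylsilyl)oxy]-1-methoxy-1,3-bis(trimethylsilyloxy)buta-1,3-diene | CC(C)(C)[Si](C)(C)O/C=C(\O[Si](C)(C)C)/C=C(/OC)O[Si](C)(C)C
F8 | step 8 | (2S)-5-[(tert-butyldimethylsilyl)oxy]-2-{[8-[(tert-butyldimethylsilyl)oxy]-3-ethyl-5,7-dihydroxy-1,4-dioxo-1,4-dihydronaphthalen-2-yl]oxy}-2-ethyl-6,8-dihydroxynaphthalene-1,3,4(2H)-trione | CCC1=C(O[C@]2(CC)C(=O)C(=O)c3c(O[Si](C)(C)C(C)(C)C)c(O)cc(O)c3C2=O)C(=O)c2c(O[Si](C)(C)C(C)(C)C)c(O)cc(O)c2C1=O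
F9 | step 2 | 4,6-dibromo-2-ethylbenzene-1,3-diol | CCc1c(O)c(Br)cc(Br)c1O
A1 | alternative 1 | 2-ethyl-3-{[(1R,2R)-2-ethyl-5,6,8-trimethoxy-1-(methoxymethoxy)-1,2,3,4-tetrahydronaphthalen-2-yl]oxy}-5,6,8-trimethoxynaphthalen-1-ol | CCc1c(O[C@]2(CC)CCc3c(OC)c(OC)cc(OC)c3[C@H]2OCOC)cc2c(OC)c(OC)cc(OC)c2c1O
A2 | alternative 1 | (1R,2R)-2-(but-1-yn-1-yloxy)-2-ethyl-5,6,8-trimethoxy-1-(methoxymethoxy)-1,2,3,4-tetrahydronaphthalene | CCC#CO[C@]1(CC)CCc2c(OC)c(OC)cc(OC)c2[C@H]1OCOC
A3 | alternative 2 | 2-[(3-ethyl-1,4,5,7,8-pentamethoxynaphthalen-2-yl)oxy]naphthalene-1,3,6,8-tetrol | Oc1cc(O)c2c(O)c(Oc3c(CC)c(OC)c4c(OC)cc(OC)c(OC)c4c3OC)c(O)cc2c1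
A4 | alternative 3 | 3-ethyl-2-{[(1R,2R)-2-ethyl-5,6,8-trimethoxy-1-(methoxymethoxy)-1,2,3,4-tetrahydronaphthalen-2-yl]oxy}-4,5,7,8-tetramethoxynaphthalen-1-ol | CCc1c(O[C@]2(CC)CCc3c(OC)c(OC)cc(OC)c3[C@H]2OCOC)c(O)c2c(OC)c(OC)cc(OC)c2c1OC
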